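**Plan**

Locants used here: C1 is the quaternary oxirane carbon, C2 is CH–OAc, C3 is CH–OBz, C4=C5 is the olefin, C6 is the oxirane CH, and C7 is the exocyclic CH2. The core is a 7-oxabicyclo[4.1.0]heptene.
Retrosynthetic cuts, in order: C3–O (benzoate introduced with inversion), the benzoyl–O bond on C7, the two oxirane bonds C1–O and C6–O, then C1–C7, then the acetyl and silyl groups on O2 and O3, and finally C2–O and C3–O back to iodobenzene.
Enabling feature: without the oxirane oxygen the carbocycle is a cyclohexa-1,3-diene (C1=C6–C5=C4) whose substituted terminus C1 adjoins the C2,C3-diol. This is the pattern of a halobenzene cis-dihydrodiol, so C1 can arrive as an sp2 C–I carbon ready to be coupled with C7.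
Forward order: the six-membered ring comes intact from iodobenzene by enzymatic dearomatisation. C7 is joined to C1 as CH2OH, the new allylic alcohol steers oxirane formation to C1=C6 rather than C4=C5, and the esters follow. The TBS group on O3 is the only helper.
Stereochemistry: C2 comes from the dioxygenase and is kept. C3 comes from the dioxygenase and is inverted by Mitsunobu benzoylation. C1 and C6 come from Sharpless epoxidation with L-(+)-tartrate, matched with the anti bias of the C2 and C3 substituents.

Key step: step 4

Assumption: iodobenzene is taken to be oxidised by toluene dioxygenase with the same regio- and enantioselectivity as the other monohalobenzenes, so 2 is the (1S,2S) diol as essentially one enantiomer.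

**Step 1**
Reactants: 1 iodobenzene
Product: 2 (1S,2S)-3-iodocyclohexa-3,5-diene-1,2-diol
Conditions: E. coli JM109(pDTG601A) whole cells (toluene dioxygenase), aerated mineral medium, pH 7, 30 °C; EtOAc extraction
Reagents that add atoms: dioxygen O=O
Why: Enzymatic arene cis-dihydroxylation (dearomatisation) of a monohalobenzene takes place at the 2,3-bond and should give one enantiomer, which sets C2 (kept) and C3 (inverted later) and leaves the C–I bond on the future C1.

**Step 2**
Reactants: 2 (1S,2S)-3-iodocyclohexa-3,5-diene-1,2-diol
Product: 3 (1S,6S)-6-[(tert-butyldimethylsilyl)oxy]-2-iodocyclohexa-2,4-dien-1-ol (O3 silylated, C2–OH free)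
Conditions: TBSCl (1.05 equiv), imidazole, DMF, −10 °C
Reagents that add atoms: tert-butyldimethylsilyl chloride CC(C)(C)[Si](C)(C)Cl
Why: This is a sterically controlled monosilylation in which the C3 hydroxyl, remote from iodine, should react ahead of the C2 hydroxyl shielded by the neighbouring C–I, and only O–H bonds change, so no stereocentre is touched.

**Step 3**
Reactants: 3 (1S,6S)-6-[(tert-butyldimethylsilyl)oxy]-2-iodocyclohexa-2,4-dien-1-ol
Product: 4 (1S,6S)-6-[(tert-butyldimethylsilyl)oxy]-2-iodocyclohexa-2,4-dien-1-yl acetate
Conditions: Ac2O, pyridine, DMAP (cat.), CH2Cl2, 0 °C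
Reagents that add atoms: acetic anhydride CC(=O)OC(C)=O
Why: DMAP-catalysed acylation of the remaining secondary alcohol runs under cold, mildly basic conditions that dihydrodiol esters tolerate without aromatising, and C2 keeps its configuration because the C–O bond is not involved.

**Step 4**
Reactants: 4 (1S,6S)-6-[(tert-butyldimethylsilyl)oxy]-2-iodocyclohexa-2,4-dien-1-yl acetate; 5 (tributylstannyl)methanol
Product: 6 (1R,6S)-6-[(tert-butyldimethylsilyl)oxy]-2-(hydroxymethyl)cyclohexa-2,4-dien-1-yl acetate (same spatial arrangement at C2; the descriptor changes with the substituent on C1)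
Conditions: Pd2(dba)3 (5 mol %), AsPh3 (20 mol %), CuI (10 mol %), NMP, 40 °C, dark
Reagents that add atoms: none
Why: Pd(0) inserts into the C1–I bond of the iododiene, the CH2OH group passes from tin through copper to palladium, and reductive elimination forms C1–C7 on the sp2 carbon without touching C2 or C3. The closest known reaction type is the Migita–Kosugi–Stille hydroxymethylation of alkenyl halides with (tributylstannyl)methanol. The step closes no ring and creates no stereocentre; its weight lies in completing the seven-carbon skeleton on a ring three operations from iodobenzene and in turning C1=C6 into the olefin of a primary allylic alcohol, the handle by which step 5 tells C1=C6 from C4=C5 and fixes C1 and C6. The selectivity needed is oxidative addition at C–I ahead of ionisation of the allylic (dienylic) C2 acetate, which would end in aromatisation, and the weak C–I bond, the poorly donating AsPh3 ligand and the low temperature should secure it. Transfer of CH2OH rather than butyl should be secured by the α-oxygen, which speeds tin-to-copper exchange of that group.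

**Step 5**
Reactants: 6 (1R,6S)-6-[(tert-butyldimethylsilyl)oxy]-2-(hydroxymethyl)cyclohexa-2,4-dien-1-yl acetate
Product: 8 (1S,2S,3S,6S)-2-acetoxy-1-(benzoyloxymethyl)-3-(tert-butyldimethylsilyloxy)-1,6-epoxycyclohex-4-ene, via epoxy alcohol 7 (not isolated)
Conditions: Ti(OiPr)4 (10 mol %), L-(+)-DET (13 mol %), TBHP (decane), 4 Å MS, CH2Cl2, −25 °C; P(OMe)3; then BzCl, Et3N, DMAP (cat.), −20 to 0 °C
Reagents that add atoms: tert-butyl hydroperoxide CC(C)(C)OO; benzoyl chloride O=C(Cl)c1ccccc1
Why: In the Sharpless asymmetric epoxidation only C1=C6 belongs to an allylic alcohol, so oxygen should go there and not to C4=C5; L-(+)-tartrate delivers it to the face anti to the C2 acetate and C3 silyl ether (reagent and substrate matched), which sets C1 (S) and C6 (S), and in situ benzoylation is the known way to secure a sensitive vinyl epoxy alcohol.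

**Step 6**
Reactants: 8 (1S,2S,3S,6S)-2-acetoxy-1-(benzoyloxymethyl)-3-(tert-butyldimethylsilyloxy)-1,6-epoxycyclohex-4-ene
Product: 9 (1S,2S,3S,6S)-2-acetoxy-1-(benzoyloxymethyl)-1,6-epoxycyclohex-4-en-3-ol (C3–OH cis to C2–OAc)
Conditions: TBAF/AcOH (1:1), THF, 0 °C; used at once
Reagents that add atoms: none
Why: Fluoride-induced Si–O cleavage buffered with acetic acid stays non-basic, so the three oxygen functions and the vinyl oxirane should survive and the cis-vicinal acetate should stay on O2, with no stereocentre affected.

**Step 7**
Reactants: 9 (1S,2S,3S,6S)-2-acetoxy-1-(benzoyloxymethyl)-1,6-epoxycyclohex-4-en-3-ol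
Product: 10 target, (1S,2S,3R,6S)-2-acetoxy-3-benzoyloxy-1-(benzoyloxymethyl)-1,6-epoxycyclohex-4-ene
Conditions: PPh3, DIAD, PhCO2H, toluene, 0 °C
Reagents that add atoms: benzoic acid O=C(O)c1ccccc1
Why: In the Mitsunobu esterification the C3 oxyphosphonium is displaced by benzoate in an SN2 process with inversion (3S to 3R); the cis C2 acetate cannot take part from the rear, and the non-polar solvent disfavours ionisation, so the trans C2/C3 diester should result.

**Compound list**
1 | iodobenzene | Ic1ccccc1 | starting material
2 | (1S,2S)-3-iodocyclohexa-3,5-diene-1,2-diol | O[C@H]1[C@@H](O)C=CC=C1I | intermediate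
3 | (1S,6S)-6-[(tert-butyldimethylsilyl)oxy]-2-iodocyclohexa-2,4-dien-1-ol | O[C@H]1[C@@H](O[Si](C)(C)C(C)(C)C)C=CC=C1I | intermediate
4 | (1S,6S)-6-[(tert-butyldimethylsilyl)oxy]-2-iodocyclohexa-2,4-dien-1-yl acetate | CC(=O)O[C@H]1[C@@H](O[Si](C)(C)C(C)(C)C)C=CC=C1I | intermediate
5 | (tributylstannyl)methanol | CCCC[Sn](CCCC)(CCCC)CO | starting material
6 | (1R,6S)-6-[(tert-butyldimethylsilyl)oxy]-2-(hydroxymethyl)cyclohexa-2,4-dien-1-yl acetate | CC(=O)O[C@H]1[C@@H](O[Si](C)(C)C(C)(C)C)C=CC=C1CO | intermediate
7 | epoxy alcohol, (1S,2S,3S,6S)-2-acetoxy-3-(tert-butyldimethylsilyloxy)-1-(hydroxymethyl)-1,6-epoxycyclohex-4-ene | CC(=O)O[C@H]1[C@@H](O[Si](C)(C)C(C)(C)C)C=C[C@@H]2O[C@@]21CO | intermediate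
8 | (1S,2S,3S,6S)-2-acetoxy-1-(benzoyloxymethyl)-3-(tert-butyldimethylsilyloxy)-1,6-epoxycyclohex-4-ene | CC(=O)O[C@H]1[C@@H](O[Si](C)(C)C(C)(C)C)C=C[C@@H]2O[C@@]21COC(=O)c1ccccc1 | intermediate
9 | (1S,2S,3S,6S)-2-acetoxy-1-(benzoyloxymethyl)-1,6-epoxycyclohex-4-en-3-ol | CC(=O)O[C@H]1[C@@H](O)C=C[C@@H]2O[C@@]21COC(=O)c1ccccc1 | intermediate
10 | (1S,2S,3R,6S)-2-acetoxy-3-benzoyloxy-1-(benzoyloxymethyl)-1,6-epoxycyclohex-4-ene | CC(=O)O[C@H]1[C@H](OC(=O)c2ccccc2)C=C[C@@H]2O[C@@]21COC(=O)c1ccccc1 | target

Total step count: 7. Longest linear sequence: 7 (1 to 10); 5 is bought.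

**Steps most likely to fail**

Step 4. Pd(0) may ionise the dienylic C2 acetate, followed by β-hydride loss and aromatisation. Transfer of the sp3 CH2OH group from tin may also be too slow, so that butyl transfer or thermal dimerisation of the diene takes over. The fallback sets out from 4 and comes back at 6. It is a Nozaki–Hiyama–Kishi reaction, in which CrCl2 with catalytic NiCl2 in DMF at room temperature turns the C1–I bond into an alkenylchromium species. This species adds to monomeric formaldehyde (from cracked paraformaldehyde). No Pd(0) and no heating are involved, esters are tolerated, and no new isolated compound arises.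

Step 5. The titanium Lewis acid may open the freshly formed vinyl oxirane, either by alkoxide attack at allylic C6 or by participation of the C2 acetate at C1. The acetyl group may also migrate to the C7 alkoxide before benzoylation. The fallback sets out from 6 and comes back at 8.
- The alcohol is benzoylated first (BzCl, pyridine, 0 °C) to give the diene benzoate F1.
- Tetraphenylporphyrin-sensitised photooxygenation (O2, hν, CH2Cl2, −20 °C) adds singlet oxygen in a [4+2] manner across C1 and C4, on the face anti to the C2 and C3 substituents, to give the 1,4-endoperoxide F2.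
- PPh3 then attacks the less hindered peroxide oxygen on C4, and the C1 alkoxide closes onto C6 in an SN2′ manner with loss of phosphine oxide. This places the oxirane on C1–C6 and the olefin at C4=C5.

Step 7. Benzoate may attack C5 (SN2′), the oxyphosphonium may undergo E2 loss with the anti C2–H, leading towards an arene oxide and aromatisation, or benzoate may attack the vinyl oxirane. The fallback sets out from 9 and comes back at 10 and separates activation from displacement.
- ClCH2SO2Cl and pyridine in CH2Cl2 at −20 °C give the chloromethanesulfonate F3.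
- F3 is displaced with inversion by caesium benzoate and 18-crown-6 in toluene at room temperature, with no acid and no betaine base present.

**Further compounds**
F0 | step 4 | none | none
F1 | step 5 | diene benzoate, (1R,6S)-2-(benzoyloxymethyl)-6-[(tert-butyldimethylsilyl)oxy]cyclohexa-2,4-dien-1-yl acetate | CC(=O)O[C@H]1[C@@H](O[Si](C)(C)C(C)(C)C)C=CC=C1COC(=O)c1ccccc1
F2 | step 5 | 1,4-endoperoxide of F1 (O–O bridge C1 to C4 anti to the C2 and C3 substituents, C5=C6) | CC(=O)O[C@H]1[C@@H](O[Si](C)(C)C(C)(C)C)[C@H]2C=C[C@]1(COC(=O)c1ccccc1)OO2
F3 | step 7 | C3 chloromethanesulfonate of 9 | CC(=O)O[C@H]1[C@@H](OS(=O)(=O)CCl)C=C[C@@H]2O[C@@]21COC(=O)c1ccccc1
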